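**Strategy.** Everything hinges on opening the ester that joins rings B and A. Its carbonyl carbon C7' is bonded on one side to C1' of ring B (between O-2' and the 6'-methyl) and on the other to O-4 of ring A, so it can be brought in as carbon monoxide. A palladium-catalysed aryloxycarbonylation unites a dibenzyl-protected iodo-orcinol, CO and the ring A monophenol, making the C1'–C7' and C7'–O4 bonds at once without activating a hindered orsellinic acid. The precursor is 1,5-bis(benzyloxy)-2-iodo-3-methylbenzene. After debenzylation of the AB ester, the same iodide is carbonylated onto the free 4'-OH to supply ring C.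

Key step: step 6

Assumption: the target has no stereocentre and no configurationally stable axis, so it is made as the one achiral compound drawn and no stereocontrol is needed.

**Step 1**
Reactants: 1 orcinol (5-methylbenzene-1,3-diol)
Product: 2 1,3-bis(benzyloxy)-5-methylbenzene
Conditions: BnBr (2.3 equiv), K2CO3 (3 equiv), DMF, 60 °C
Reagents that add atoms: benzyl bromide, BrCc1ccccc1
Why: Williamson ether synthesis on both unhindered phenoxides of a symmetric diphenol should give the bis(benzyl ether) cleanly.

**Step 2**
Reactants: 2 1,3-bis(benzyloxy)-5-methylbenzene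
Product: 3 1,5-bis(benzyloxy)-2-iodo-3-methylbenzene
Conditions: NIS (1.05 equiv), MeCN, 0 °C to rt, dark
Reagents that add atoms: N-iodosuccinimide, O=C1CCC(=O)N1I
Why: Electrophilic aromatic iodination should occur at C4 (equivalent to C6 by symmetry), which is para to one benzyloxy group, ortho to the other and less crowded than C2 between the two ethers.

**Step 3**
Reactants: 4 methyl orsellinate (methyl 2,4-dihydroxy-6-methylbenzoate)
Product: 5 methyl 4-(benzyloxy)-2-hydroxy-6-methylbenzoate
Conditions: BnBr (1.05 equiv), K2CO3 (1.2 equiv), acetone, reflux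
Reagents that add atoms: benzyl bromide, BrCc1ccccc1
Why: Williamson etherification is selective for the 4-OH because the 2-OH is tied up in a hydrogen bond to the ester carbonyl and is less acidic and less nucleophilic.

**Step 4**
Reactants: 5 methyl 4-(benzyloxy)-2-hydroxy-6-methylbenzoate
Product: 6 methyl 4-(benzyloxy)-2-methoxy-6-methylbenzoate
Conditions: MeI (3 equiv), K2CO3 (3 equiv), DMF, 50 °C
Reagents that add atoms: iodomethane, CI
Why: Williamson O-methylation with excess iodomethane in a dipolar aprotic solvent overcomes the chelation of the remaining phenol, which is the only nucleophilic site left.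

**Step 5**
Reactants: 6 methyl 4-(benzyloxy)-2-methoxy-6-methylbenzoate
Product: 7 methyl 4-hydroxy-2-methoxy-6-methylbenzoate
Conditions: H2 (1 atm), 10% Pd/C, EtOAc, rt
Reagents that add atoms: none
Why: Catalytic hydrogenolysis cleaves the benzyl aryl ether and leaves the methyl ether and methyl ester untouched.

**Step 6**
Reactants: 3 1,5-bis(benzyloxy)-2-iodo-3-methylbenzene (1.2 equiv); 8 carbon monoxide; 7 methyl 4-hydroxy-2-methoxy-6-methylbenzoate
Product: 9 methyl 4-{[2,4-bis(benzyloxy)-6-methylbenzoyl]oxy}-2-methoxy-6-methylbenzoate (AB depside bis(benzyl ether))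
Conditions: Pd(OAc)2 (5 mol %), Xantphos (7.5 mol %), Et3N (2.5 equiv), CO (1 atm, balloon), toluene, 90 °C
Reagents that add atoms: carbon monoxide, [C-]#[O+] (compound 8, also listed as reactant)
Why: Pd(0) inserts into the C–I bond of 3, CO undergoes migratory insertion to give an aroyl-palladium(II) species, and the triethylammonium phenoxide of 7 displaces iodide and leaves with the acyl group by C–O reductive elimination, regenerating Pd(0). The closest known reaction type is the palladium-catalysed aryloxycarbonylation (carbonylative esterification) of aryl iodides with phenols under atmospheric CO. No ring is closed and no stereocentre is created. Acyl capture must outrun direct Ullmann-type aryl ether formation and hydrodeiodination; the wide-bite-angle diphosphine under CO favours insertion, and insertion relieves the crowding of the di-ortho-substituted aryl–palladium bond. Reaction at a single oxygen is secured because 7 has only one OH (its 2-oxygen is a methyl ether), while the benzyl ethers, the methyl ester and the new aryl ester, shielded by 2'-OBn and 6'-Me, should be inert to Et3N at 90 °C.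

**Step 7**
Reactants: 9 AB depside bis(benzyl ether)
Product: 10 methyl 4-[(2,4-dihydroxy-6-methylbenzoyl)oxy]-2-methoxy-6-methylbenzoate (AB diol)
Conditions: H2 (1 atm), 10% Pd/C, EtOAc/THF, rt
Reagents that add atoms: none
Why: Neutral catalytic hydrogenolysis removes both benzyl ethers, the aryl ester and methyl ester are inert to it, and the alcohol-free solvent excludes transesterification.

**Step 8**
Reactants: 10 AB diol; 3 1,5-bis(benzyloxy)-2-iodo-3-methylbenzene (1.05 equiv); 8 carbon monoxide
Product: 11 methyl 4-{[4-{[2,4-bis(benzyloxy)-6-methylbenzoyl]oxy}-2-hydroxy-6-methylbenzoyl]oxy}-2-methoxy-6-methylbenzoate (ABC tridepside bis(benzyl ether))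
Conditions: Pd(OAc)2 (5 mol %), Xantphos (7.5 mol %), Et3N (1.5 equiv), CO (1 atm), 1,4-dioxane, 80 °C
Reagents that add atoms: carbon monoxide, [C-]#[O+] (compound 8, also listed as reactant)
Why: The same palladium-catalysed aryloxycarbonylation should acylate the 4'-OH, which is the more acidic (para to the ester carbonyl) and unhindered phenol, whereas the 2'-OH is held in an intramolecular hydrogen bond to the depside carbonyl; a weak amine base and near-stoichiometric iodide limit a second acylation.

**Step 9**
Reactants: 11 ABC tridepside bis(benzyl ether)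
Product: 12 methyl 4-{[4-[(2,4-dihydroxy-6-methylbenzoyl)oxy]-2-hydroxy-6-methylbenzoyl]oxy}-2-methoxy-6-methylbenzoate (target)
Conditions: H2 (1 atm), 10% Pd/C, THF/EtOAc, rt; filtration with warm THF
Reagents that add atoms: none
Why: Catalytic hydrogenolysis of the two remaining benzyl ethers under neutral conditions should free the ring C diol without touching either depside ester, the methyl ester or the methyl ether.

**Compound list**
1 | orcinol (5-methylbenzene-1,3-diol) | Cc1cc(O)cc(O)c1 | starting material
2 | 1,3-bis(benzyloxy)-5-methylbenzene | Cc1cc(OCc2ccccc2)cc(OCc2ccccc2)c1 | intermediate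
3 | 1,5-bis(benzyloxy)-2-iodo-3-methylbenzene | Cc1cc(OCc2ccccc2)cc(OCc2ccccc2)c1I | intermediate
4 | methyl orsellinate (methyl 2,4-dihydroxy-6-methylbenzoate) | COC(=O)c1c(C)cc(O)cc1O | starting material
5 | methyl 4-(benzyloxy)-2-hydroxy-6-methylbenzoate | COC(=O)c1c(C)cc(OCc2ccccc2)cc1O | intermediate
6 | methyl 4-(benzyloxy)-2-methoxy-6-methylbenzoate | COC(=O)c1c(C)cc(OCc2ccccc2)cc1OC | intermediate
7 | methyl 4-hydroxy-2-methoxy-6-methylbenzoate | COC(=O)c1c(C)cc(O)cc1OC | intermediate
8 | carbon monoxide | [C-]#[O+] | starting material
9 | methyl 4-{[2,4-bis(benzyloxy)-6-methylbenzoyl]oxy}-2-methoxy-6-methylbenzoate | COC(=O)c1c(C)cc(OC(=O)c2c(C)cc(OCc3ccccc3)cc2OCc2ccccc2)cc1OC | intermediate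
10 | methyl 4-[(2,4-dihydroxy-6-methylbenzoyl)oxy]-2-methoxy-6-methylbenzoate | COC(=O)c1c(C)cc(OC(=O)c2c(C)cc(O)cc2O)cc1OC | intermediate
11 | methyl 4-{[4-{[2,4-bis(benzyloxy)-6-methylbenzoyl]oxy}-2-hydroxy-6-methylbenzoyl]oxy}-2-methoxy-6-methylbenzoate | COC(=O)c1c(C)cc(OC(=O)c2c(C)cc(OC(=O)c3c(C)cc(OCc4ccccc4)cc3OCc3ccccc3)cc2O)cc1OC | intermediate
12 | methyl 4-{[4-[(2,4-dihydroxy-6-methylbenzoyl)oxy]-2-hydroxy-6-methylbenzoyl]oxy}-2-methoxy-6-methylbenzoate | COC(=O)c1c(C)cc(OC(=O)c2c(C)cc(OC(=O)c3c(C)cc(O)cc3O)cc2O)cc1OC | target

**Total step count:** 9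
**Longest linear sequence:** 7 steps (methyl orsellinate 4 through steps 3, 4, 5, 6, 7, 8 and 9 to 12)

**Steps most likely to fail**

Step 8. The second carbonylation may lose site control, with acylation at the chelated 2'-OH or at both phenols, and the phenoxide may exchange into the existing depside ester under base and heat. The fallback sets out from 3. Iodine–lithium exchange (n-BuLi, THF, −78 °C) should give [2,4-bis(benzyloxy)-6-methylphenyl]lithium F1, which is quenched with CO2 and acidified to 2,4-bis(benzyloxy)-6-methylbenzoic acid F2. Trifluoroacetic anhydride in dry toluene at rt converts this in the flask into 2,4-bis(benzyloxy)-6-methylbenzoic trifluoroacetic anhydride F3. F3 acylates the unchelated 4'-OH of 10 without any base, the classical depside condensation, and the route is rejoined at 11.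

Step 6. Turnover may be slow with the electron-rich, doubly ortho-substituted iodide, so that hydrodeiodination, direct aryl ether formation or catalyst precipitation under CO compete with ester formation. The fallback sets out from 3 and replaces catalysis by acyl substitution. [2,4-Bis(benzyloxy)-6-methylphenyl]lithium F1 and 2,4-bis(benzyloxy)-6-methylbenzoic acid F2 are made as above. Oxalyl chloride with catalytic DMF in CH2Cl2 then gives 2,4-bis(benzyloxy)-6-methylbenzoyl chloride F4. F4 is coupled with 7 (Et3N, DMAP, CH2Cl2, rt), and the route is rejoined at 9.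

Step 2. Iodination may be unselective, with attack at the position between the two ethers or a second iodination, giving mixtures that are hard to separate. The fallback sets out from 2. NBS in MeCN at 0 °C should give 1,5-bis(benzyloxy)-2-bromo-3-methylbenzene F5, which is purified by crystallisation. Bromine–lithium exchange (n-BuLi, THF, −78 °C) to [2,4-bis(benzyloxy)-6-methylphenyl]lithium F1 and a quench with I2 bring the route back at 3.

**Further compounds**
F1 | step 8 | [2,4-bis(benzyloxy)-6-methylphenyl]lithium | [Li]c1c(C)cc(OCc2ccccc2)cc1OCc1ccccc1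
F2 | step 8 | 2,4-bis(benzyloxy)-6-methylbenzoic acid | Cc1cc(OCc2ccccc2)cc(OCc2ccccc2)c1C(O)=O
F3 | step 8 | 2,4-bis(benzyloxy)-6-methylbenzoic trifluoroacetic anhydride | Cc1cc(OCc2ccccc2)cc(OCc2ccccc2)c1C(=O)OC(=O)C(F)(F)F
F4 | step 6 | 2,4-bis(benzyloxy)-6-methylbenzoyl chloride | Cc1cc(OCc2ccccc2)cc(OCc2ccccc2)c1C(Cl)=O
F5 | step 2 | 1,5-bis(benzyloxy)-2-bromo-3-methylbenzene | Cc1cc(OCc2ccccc2)cc(OCc2ccccc2)c1Br
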